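**Retrosynthetic overview**
1. The C8 carbonyl and the acetate are installed last, by a singlet-oxygen ene reaction, dehydration and acetylation of an exocyclic s-trans diene alcohol (C8–O bond formation).
2. The diene alcohol comes from a bromochloro β-hydroxy spiroketone by C8–C9 dehydrogenation and C7=O to C7=CH2 conversion. Br and Cl come from a chelate-directed anti bromochlorination of the ring B alkene.
3. The key disconnection is C1–O. The β-hydroxy spiroketone comes from a face-selective epoxidation of a cyclohexadienyl cyclopentanol, followed by a semipinacol ring expansion that sets C1 and spiro C6.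
4. The cyclohexadienyl carbinol comes from isoprene and 1-ethynyl-2,2-dimethylcyclopentanol by [4+2]. The alkynol comes from 2,2-dimethylcyclopentanone and ethynylmagnesium bromide.
5. Ring order: purchased cyclopentane, then ring B ([4+2]), then ring A (five- to six-membered ring expansion that creates the spiro centre).

Numbering (spiro[5.5]undecane = chamigrane numbering): ring B is C1(O)–C2–C3(Me,Cl)–C4(Br)–C5, C6 is the spiro atom, ring A is C7–C8–C9–C10–C11(Me2), and C14 is the CH2 on C7. The "lower face" of ring B is the face that carries the C1 oxygen.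

The ligand of step 3 has to deliver oxygen to the face drawn; which enantiomer does so is not assigned in advance.

**Step 1**
Reactants: 1 2,2-dimethylcyclopentan-1-one; 2 ethynylmagnesium bromide
Product: 3 (±)-1-ethynyl-2,2-dimethylcyclopentan-1-ol
Conditions: THF, 0 °C to rt; aq NH4Cl
Reagents that add atoms: none
Why: 1,2-addition of an alkynyl Grignard reagent to a ketone gives the racemic tertiary propargylic alcohol, and its stereocentre is erased in step 3, so no control is needed here.

**Step 2**
Reactants: 3 (±)-1-ethynyl-2,2-dimethylcyclopentan-1-ol; 4 isoprene (2-methylbuta-1,3-diene)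
Product: 5 (±)-2,2-dimethyl-1-(4-methylcyclohexa-1,4-dien-1-yl)cyclopentan-1-ol
Conditions: CoBr2(dppe) (5 mol %), Zn (10 mol %), ZnI2 (10 mol %), CH2Cl2, rt
Reagents that add atoms: none
Why: This is a cobalt-catalysed neutral [4+2] cycloaddition of an unactivated terminal alkyne (Zn reduces the precatalyst to monovalent cobalt), and the dppe ligand gives the 1,4-("para") regioisomer, so ring B forms as the skipped diene with the methyl group para to the carbinol arm and no new stereocentre.

**Step 3**
Reactants: 5 (±)-2,2-dimethyl-1-(4-methylcyclohexa-1,4-dien-1-yl)cyclopentan-1-ol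
Product: 7 (1S,6S)-1-hydroxy-3,11,11-trimethylspiro[5.5]undec-3-en-7-one, via epoxy alcohol 6 (not isolated)
Conditions: Hf(OtBu)4 (10 mol %), C2-symmetric bishydroxamic acid L* [trans-N,N'-dihydroxy-N,N'-bis(3,3,3-triphenylpropanoyl)cyclohexane-1,2-diamine, 12 mol %, enantiomer giving (1S,6S)-7], cumene hydroperoxide (1.5 equiv), toluene, 0 °C, full conversion; then ZnBr2 (20 mol %), CH2Cl2, 0 °C to rt
Reagents that add atoms: cumene hydroperoxide, CC(C)(OO)c1ccccc1
Why: Proposed new method: an enantioconvergent hydroxyl-directed epoxidation coupled to a semipinacol ring expansion; the tetravalent hafnium bishydroxamate peroxide binds either enantiomer of the tertiary alkoxide, each enantiomer can turn its CMe2 arm away from the metal by using one of two O–C7–C6=C1 rotamers on the same alkene face, so the ligand pocket reads only the prochiral faces of the flat diene and forms the C1–O and C6–O bonds on the lower face of both (the remote C3=C4 alkene is not tethered to the metal and stays intact); ZnBr2 then ionises the tertiary C6–O bond while the more substituted C7–C11 bond migrates antiperiplanar to it, which places C11 anti and C7 syn to the C1 oxygen, fixes C1 (S) and spiro C6, builds ring A and erases the racemic carbinol centre as the C7 ketone; the closest known reaction types are the bishydroxamate-metal epoxidation of achiral tertiary allylic alcohols and the Lewis-acid semipinacol rearrangement of 2,3-epoxy alcohols.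

**Step 4**
Reactants: 7 (1S,6S)-1-hydroxy-3,11,11-trimethylspiro[5.5]undec-3-en-7-one
Product: 8 (1S,3R,4R,6S)-4-bromo-3-chloro-1-hydroxy-3,11,11-trimethylspiro[5.5]undecan-7-one
Conditions: ClTi(OiPr)3 (1.1 equiv), NBS (1.05 equiv), hexanes–CH2Cl2, −20 °C; H2O
Reagents that add atoms: N-bromosuccinimide, O=C1CCC(=O)N1Br; chlorotitanium triisopropoxide ClTi(OiPr)3, CC(C)O[Ti](Cl)(OC(C)C)OC(C)C
Why: Proposed new method: a chelate-directed diastereoselective bromochlorination of a homoallylic β-hydroxy ketone; ring B sits with C11 equatorial and the C7 carbonyl axial, so the equatorial C1 alkoxide and the carbonyl oxygen (O···O about 2.8 Å) clamp the chlorotitanium unit under the lower face, NBS can build the bromonium ion only on the open upper face, and titanium-bound chloride opens it from below at the tertiary, more cationic C3 (anti, Markovnikov), which gives C4–Br (R) anti and C3–Cl (R) syn to the C1 oxygen, the all-equatorial array of the target; the closest known reaction type is the alkoxide-directed bromochlorination of allylic alcohols with NBS and ClTi(OiPr)3.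

**Step 5**
Reactants: 8 (1S,3R,4R,6S)-4-bromo-3-chloro-1-hydroxy-3,11,11-trimethylspiro[5.5]undecan-7-one
Product: 10 (1S,3R,4R,6S)-4-bromo-3-chloro-3,11,11-trimethyl-1-(trimethylsilyloxy)spiro[5.5]undec-8-en-7-one, via bis-silyl enol ether 9 (not isolated)
Conditions: TMSOTf (2.5 equiv), Et3N (4 equiv), CH2Cl2, 0 °C; then Pd(OAc)2 (1.05 equiv), MeCN, rt
Reagents that add atoms: trimethylsilyl triflate, C[Si](C)(C)OS(=O)(=O)C(F)(F)F
Why: Soft enolisation can only go toward C8 because C6 is quaternary, the same reagent caps the C1 alcohol (which shuts down retro-aldol cleavage), and Saegusa–Ito oxidation (palladium enolate, β-hydride elimination) then gives the C8=C9 enone under neutral conditions that leave the alkyl halides and all four stereocentres untouched.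

**Step 6**
Reactants: 10 (1S,3R,4R,6S)-4-bromo-3-chloro-3,11,11-trimethyl-1-(trimethylsilyloxy)spiro[5.5]undec-8-en-7-one
Product: 12 (1S,3R,4R,6R)-4-bromo-3-chloro-3,11,11-trimethyl-7-methylidenespiro[5.5]undec-8-en-1-ol, via silyl-protected diene 11 (not isolated)
Conditions: Cp2TiMe2 (3 equiv), toluene, 65 °C, dark; then K2CO3 (cat.), MeOH, 0 °C
Reagents that add atoms: dimethyltitanocene Cp2TiMe2, [CH3-].[CH3-].[Ti+4].[cH-]1cccc1.[cH-]1cccc1
Why: In this Petasis methylenation the thermally generated Cp2Ti=CH2 is small, non-basic and free of aluminium Lewis acids, so it converts the hindered enone carbonyl into the exocyclic methylene by [2+2]/retro-[2+2] without E2 loss of HBr or HCl and without ionising the tertiary chloride, and catalytic carbonate in methanol then removes the labile silyl ether.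

**Step 7**
Reactants: 12 (1S,3R,4R,6R)-4-bromo-3-chloro-3,11,11-trimethyl-7-methylidenespiro[5.5]undec-8-en-1-ol
Product: 15 (1S,3R,4R,6R)-1-acetoxy-4-bromo-3-chloro-3,11,11-trimethyl-7-methylidenespiro[5.5]undec-9-en-8-one (CNP0161807.1), via C8 hydroperoxide 13 (not isolated), via C8 peracetate 14 (not isolated)
Conditions: O2, tetraphenylporphyrin (1 mol %), white LED, CH2Cl2, 0 °C; then Ac2O, pyridine, DMAP (cat.), 0 °C to rt
Reagents that add atoms: dioxygen, O=O; acetic anhydride, CC(=O)OC(C)=O
Why: This is a Schenck ene reaction followed by a Kornblum–DeLaMare-type dehydration, in which the diene is locked s-trans so [4+2] addition of singlet oxygen is impossible, the only allylic hydrogens sit on C10 so oxygen is delivered to C8 with alkene shift to C9=C10, and Ac2O/pyridine/DMAP then acylates the hydroperoxide (loss of acetic acid across the doubly allylic C8–H gives the cross-conjugated dienone) and acetylates the C1 alcohol with retention, touching no stereocentre.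

**Compound list**
1 | 2,2-dimethylcyclopentan-1-one | CC1(C)CCCC1=O | starting material
2 | ethynylmagnesium bromide | C#C[Mg]Br | starting material
3 | (±)-1-ethynyl-2,2-dimethylcyclopentan-1-ol | C#CC1(O)CCCC1(C)C | intermediate
4 | isoprene | C=CC(C)=C | starting material
5 | (±)-2,2-dimethyl-1-(4-methylcyclohexa-1,4-dien-1-yl)cyclopentan-1-ol | CC1=CCC(=CC1)C2(O)CCCC2(C)C | intermediate
6 | 1-[(1R,6S)-4-methyl-7-oxabicyclo[4.1.0]hept-3-en-1-yl]-2,2-dimethylcyclopentan-1-ol (both carbinol epimers, not isolated) | CC1=CC[C@]2(O[C@H]2C1)C3(O)CCCC3(C)C | intermediate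
7 | (1S,6S)-1-hydroxy-3,11,11-trimethylspiro[5.5]undec-3-en-7-one | O=C1CCCC(C)(C)[C@]12CC=C(C)C[C@@H]2O | intermediate
8 | (1S,3R,4R,6S)-4-bromo-3-chloro-1-hydroxy-3,11,11-trimethylspiro[5.5]undecan-7-one | O=C1CCCC(C)(C)[C@]12C[C@@H](Br)[C@](C)(Cl)C[C@@H]2O | intermediate
9 | (1S,3R,4R,6S)-4-bromo-3-chloro-3,11,11-trimethyl-1,7-bis(trimethylsilyloxy)spiro[5.5]undec-7-ene (not isolated) | C[Si](C)(C)OC1=CCCC(C)(C)[C@]12C[C@@H](Br)[C@](C)(Cl)C[C@@H]2O[Si](C)(C)C | intermediate
10 | (1S,3R,4R,6S)-4-bromo-3-chloro-3,11,11-trimethyl-1-(trimethylsilyloxy)spiro[5.5]undec-8-en-7-one | O=C1C=CCC(C)(C)[C@]12C[C@@H](Br)[C@](C)(Cl)C[C@@H]2O[Si](C)(C)C | intermediate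
11 | (1S,3R,4R,6R)-4-bromo-3-chloro-3,11,11-trimethyl-7-methylidene-1-(trimethylsilyloxy)spiro[5.5]undec-8-ene (not isolated) | C=C1C=CCC(C)(C)[C@]12C[C@@H](Br)[C@](C)(Cl)C[C@@H]2O[Si](C)(C)C | intermediate
12 | (1S,3R,4R,6R)-4-bromo-3-chloro-3,11,11-trimethyl-7-methylidenespiro[5.5]undec-8-en-1-ol | C=C1C=CCC(C)(C)[C@]12C[C@@H](Br)[C@](C)(Cl)C[C@@H]2O | intermediate
13 | (1S,3R,4R,6R)-4-bromo-3-chloro-8-hydroperoxy-3,11,11-trimethyl-7-methylidenespiro[5.5]undec-9-en-1-ol (C8 epimers, not isolated) | C=C1C(OO)C=CC(C)(C)[C@]12C[C@@H](Br)[C@](C)(Cl)C[C@@H]2O | intermediate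
14 | (1S,3R,4R,6R)-1-acetoxy-8-(acetylperoxy)-4-bromo-3-chloro-3,11,11-trimethyl-7-methylidenespiro[5.5]undec-9-ene (C8 epimers, not isolated) | C=C1C(OOC(C)=O)C=CC(C)(C)[C@]12C[C@@H](Br)[C@](C)(Cl)C[C@@H]2OC(C)=O | intermediate
15 | (1S,3R,4R,6R)-1-acetoxy-4-bromo-3-chloro-3,11,11-trimethyl-7-methylidenespiro[5.5]undec-9-en-8-one | C=C1C(=O)C=CC(C)(C)[C@]12C[C@@H](Br)[C@](C)(Cl)C[C@@H]2OC(C)=O | target

Total step count: 7. Longest linear sequence: 7.

**Steps most likely to fail**

**Step 3 (new).**
- Risks: the mismatched carbinol enantiomer may react slowly or on the other face, which lowers the ee. C8 may migrate instead of C11. The diene epoxide may aromatise under Lewis acid.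
- Fallback: known chemistry, using chirality relay from a resolved carbinol instead of catalyst control. It sets out from 3 and comes back at 7.
- Racemic 3 is separated by preparative chiral-phase SFC to give (S)-1-ethynyl-2,2-dimethylcyclopentan-1-ol F1.
- The cobalt [4+2] of step 2 converts this into (S)-2,2-dimethyl-1-(4-methylcyclohexa-1,4-dien-1-yl)cyclopentan-1-ol F2.
- Achiral VO(acac)2/t-BuOOH (CH2Cl2, 0 °C) epoxidises syn to the hydroxyl through the rotamer that keeps the CMe2 arm out of the alkene plane. This gives the single epoxy alcohol (1S)-1-[(1R,6S)-4-methyl-7-oxabicyclo[4.1.0]hept-3-en-1-yl]-2,2-dimethylcyclopentan-1-ol F3.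
- ZnBr2 then rearranges it to 7.

**Step 4 (new).**
- Risks: the bromonium ion may form on the lower face. Chloride may open it diaxially at C4. The carbonyl oxygen may participate.
- Fallback: a known two-stage halohydrin route. It sets out from 7 and comes back at 8.
- NBS in aqueous acetone (0 °C) gives the trans bromohydrin (1S,3R,4R,6S)-4-bromo-1,3-dihydroxy-3,11,11-trimethylspiro[5.5]undecan-7-one F4. Unlike the dihalides, this diol is easily separated from its diastereomer on silica.
- Dry HCl in CH2Cl2 (−20 °C) then replaces only the tertiary hydroxyl. Ionisation is assisted by the neighbouring bromine, so chloride enters anti to bromine with overall retention and gives 8.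

**Step 7.**
- Risks: the cis-disubstituted alkene of the s-trans diene may react too slowly with singlet oxygen. The bis-allylic hydroperoxide may rearrange.
- Fallback: selenium dioxide allylic oxidation and IBX dehydrogenation in place of photooxygenation. It sets out from 8, replaces steps 5 to 7, comes back at 15 and is one step longer.
- Cp2TiMe2 (excess, toluene, 65 °C) methylenates the saturated ketone to (1S,3R,4R,6R)-4-bromo-3-chloro-3,11,11-trimethyl-7-methylidenespiro[5.5]undecan-1-ol F5.
- Ac2O/DMAP gives (1S,3R,4R,6R)-1-acetoxy-4-bromo-3-chloro-3,11,11-trimethyl-7-methylidenespiro[5.5]undecane F6.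
- SeO2 (cat.)/t-BuOOH hydroxylates the only allylic CH2 (C8) to (1S,3R,4R,6R)-1-acetoxy-4-bromo-3-chloro-8-hydroxy-3,11,11-trimethyl-7-methylidenespiro[5.5]undecane F7.
- IBX (4 equiv, DMSO, 70 °C) oxidises the alcohol to the α-methylene ketone and dehydrogenates C9–C10 in the same pot to give 15.

**Further compounds**
F1 | step 3 | (S)-1-ethynyl-2,2-dimethylcyclopentan-1-ol | C#C[C@]1(O)CCCC1(C)C
F2 | step 3 | (S)-2,2-dimethyl-1-(4-methylcyclohexa-1,4-dien-1-yl)cyclopentan-1-ol | CC1=CCC(=CC1)[C@]2(O)CCCC2(C)C
F3 | step 3 | (1S)-1-[(1R,6S)-4-methyl-7-oxabicyclo[4.1.0]hept-3-en-1-yl]-2,2-dimethylcyclopentan-1-ol | CC1=CC[C@]2(O[C@H]2C1)[C@]3(O)CCCC3(C)C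
F4 | step 4 | (1S,3R,4R,6S)-4-bromo-1,3-dihydroxy-3,11,11-trimethylspiro[5.5]undecan-7-one | O=C1CCCC(C)(C)[C@]12C[C@@H](Br)[C@](C)(O)C[C@@H]2O
F5 | step 7 | (1S,3R,4R,6R)-4-bromo-3-chloro-3,11,11-trimethyl-7-methylidenespiro[5.5]undecan-1-ol | C=C1CCCC(C)(C)[C@]12C[C@@H](Br)[C@](C)(Cl)C[C@@H]2O
F6 | step 7 | (1S,3R,4R,6R)-1-acetoxy-4-bromo-3-chloro-3,11,11-trimethyl-7-methylidenespiro[5.5]undecane | C=C1CCCC(C)(C)[C@]12C[C@@H](Br)[C@](C)(Cl)C[C@@H]2OC(C)=O
F7 | step 7 | (1S,3R,4R,6R)-1-acetoxy-4-bromo-3-chloro-8-hydroxy-3,11,11-trimethyl-7-methylidenespiro[5.5]undecane (C8 epimers) | C=C1C(O)CCC(C)(C)[C@]12C[C@@H](Br)[C@](C)(Cl)C[C@@H]2OC(C)=O
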